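common to all: starting material 0.19 M; partner 0.380 M; capture agent 0.190 M; free catalyst 0.38 mM; time 12 h
- Sunday's: at 90 °C until 8.0 h, from then on at 30 °C
- Thursday's: temperature 90 °C
- Monday's: temperature 30 °C
- Wednesday's: temperature 60 °C

- the flask that comes out highest in amount of product, in percent of the starting material charged, or "all alike" when all lie within 1.5 percentage points (Sunday's / Thursday's / Monday's / Wednesday's / all alike)
- product at the end, in percent of the starting material charged, Sunday's
- product at the end, in percent of the starting material charged, Thursday's
- product at the end, in percent of the starting material charged, Monday's
- product at the end, in percent of the starting material charged, Wednesday's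

- the constants hold at 60 °C; other temperatures follow from the activation energies and enthalpies

    partner + catalyst intermediate → free catalyst + product (k1 = 20 M⁻¹ h⁻¹, Ea1 = 50.0 kJ mol⁻¹)
    open intermediate + capture agent → trapped intermediate (k2 = 0.24 M⁻¹ h⁻¹, Ea2 = 70.0 kJ mol⁻¹)
    starting material + free catalyst → free catalyst + open intermediate (k3 = 120 M⁻¹ h⁻¹, Ea3 = 77.0 kJ mol⁻¹)
    free catalyst + open intermediate ⇌ catalyst intermediate (K4 = 110 M⁻¹, k4 = 6100 M⁻¹ h⁻¹, Ea4 = 54.0 kJ mol⁻¹, ΔH4 = 34.0 kJ mol⁻¹)
    (constants at 60 °C)

Slowness was where I began. Free catalyst turns starting material into open intermediate, that intermediate binds free catalyst as catalyst intermediate, and partner releases the catalyst with product, so I asked how slowly this last step lets product appear. With the whole catalyst bound and partner held at its charge, Thursday's flask at 90 °C makes 81.0% of the starting material as product in 12 h. I called this the turnover ceiling: the constant of the partner step at the flask's temperature, times c(partner), times the catalyst charged, times the time, divided by the starting material charged. Wednesday's ceiling is 18.2%, Monday's 3.06%, and Sunday's, with its cooling at 8.0 h, 55.0%.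

Turned round, the question was what it would take for a cooler flask to pass Thursday's. Since Wednesday's stays under its ceiling, Thursday's would have to reach less than 22.5% of its own. So I reckoned its working share, leaving the capture agent out. At the start, step 3 per free catalyst ran 6.71 times as fast as step 1 per bound catalyst. From those two rates at the starting charges, my first estimate of the bound share of the catalyst in Thursday's was 87.0%. My first answer was 70.5%. I put it back: that much product means starting material averaging 64.7% of its charge and partner 82.4% of its own, so my estimate of the bound share becomes 84.1%. The second round gave 56.1%, which is 3.08 times Wednesday's ceiling. Sunday's ceiling also lay below that figure, so I committed to Thursday's.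

The forecast named Thursday's, with 40% for Sunday's, 56% for Thursday's, 0.5% for Monday's and 10.4% for Wednesday's, on the ground that “product formation is capped by the partner step's turnover of that limited pool”.

The simulation put Thursday's highest at 50.7%, with Sunday's at 36.7%, Wednesday's at 9.60% and Monday's at 0.244%. My Thursday's figure stood 5.4 percentage points too high. Thursday's flask held 23.5% as trapped intermediate after 12.0 h. Against the ceiling, the flask reached a working share of 62.6%.

The repeat of Thursday's at 75 °C has a ceiling of 39.7%, and that working share turns it into 24.9%. The computed flask gave 25.2%.

(All constants were set for the occasion; the rest is arithmetic.)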